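The chromone is cut through its pyranone ring (ring C) at O1–C8a, C4–C4a and O1–C2. The key step exploits the ortho relationship on the benzene ring (ring A) between C8a, which carries O1, and C4a, which carries the C4 carbonyl, with the C5 oxygen on the next carbon beyond C4a: a benzyne with an alkoxy group beside its triple bond delivers oxygen and acyl carbon in exactly this orientation. In one operation 3,5-dimethoxybenzyne inserts into the carboxyl C–O bond of a chiral 2-ynoic acid and the freed phenoxide closes ring C. The precursors are a silyl aryl triflate from 3,5-dimethoxyphenol and (R)-5-(methoxymethoxy)undec-10-en-2-ynoic acid from a resolved epoxide.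

Key step: step 8

Remark on the chemistry: the carbinol is carried as a methoxymethyl (MOM) ether, not a silyl ether, because the key step runs in hot excess fluoride and the acetal falls to the same BCl3 that frees the 5-hydroxyl; (R,R)-(salen)Co(OAc) is assumed to leave the (R)-epoxide, as is usual for alkyl-substituted terminal epoxides.

Step 1
Reactants: 1 3,5-dimethoxyphenol
Product: 2 3,5-dimethoxyphenyl N-isopropylcarbamate
Conditions: i-PrNCO (1.5 equiv), Et3N (0.2 equiv), CH2Cl2, rt
Reagents that add atoms: isopropyl isocyanate, CC(C)N=C=O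
Why: Amine-catalysed addition of the phenol O–H across the isocyanate (carbamoylation) is clean, and the N-isopropyl carbamate is both a strong ortho-directing group and removable later under mild base.

Step 2
Reactants: 2 3,5-dimethoxyphenyl N-isopropylcarbamate
Product: 6 3,5-dimethoxy-2-(trimethylsilyl)phenyl N-isopropylcarbamate, via N-silyl carbamate 3 (not isolated), via aryllithium 4 (not isolated), via N-silyl arylsilane 5 (not isolated)
Conditions: TBSOTf (1.1 equiv), TMEDA (1.1 equiv), Et2O, 0 °C → rt; TMEDA (2 equiv), n-BuLi (2.1 equiv), −78 °C; TMSCl (3.5 equiv), −78 °C → rt; aq. NaHSO4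
Reagents that add atoms: chlorotrimethylsilane, C[Si](C)(C)Cl
Why: In a directed ortho-metalation the N-silyl group made in the flask masks the N–H and suppresses the anionic ortho-Fries shift, the carbamate and the 3-methoxy group together steer n-BuLi/TMEDA to C2, the aryllithium is trapped by TMSCl, and the N-silyl group is lost in the acidic work-up.

Step 3
Reactants: 6 3,5-dimethoxy-2-(trimethylsilyl)phenyl N-isopropylcarbamate
Product: 8 3,5-dimethoxy-2-(trimethylsilyl)phenyl trifluoromethanesulfonate, via silylphenol 7 (not isolated)
Conditions: DBU (1.5 equiv), Et2NH (1.2 equiv), MeCN, 40 °C; then PhNTf2 (1.5 equiv), rt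
Reagents that add atoms: N-phenylbis(trifluoromethanesulfonimide), O=S(=O)(N(c1ccccc1)S(=O)(=O)C(F)(F)F)C(F)(F)F
Why: DBU removes the carbamate N–H and expels the phenoxide by an E1cB elimination, Et2NH scavenges the isocyanate, and the phenoxide is O-sulfonylated by PhNTf2 in the same flask (carbamate cleavage followed by triflation).

Step 4
Reactants: 9 racemic 1,2-epoxy-7-octene
Product: 10 (R)-1,2-epoxy-7-octene
Conditions: (R,R)-(salen)Co(OAc) (trivalent cobalt, salen = N,N′-bis(3,5-di-tert-butylsalicylidene)cyclohexane-1,2-diaminate, 0.5 mol%), H2O (0.55 equiv), minimal THF, 0 °C → rt; distillation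
Reagents that add atoms: none
Why: In the Jacobsen hydrolytic kinetic resolution the catalyst should hydrolyse the (S)-epoxide selectively, so the unreacted (R)-epoxide, whose C2 becomes the carbinol stereocentre of the target, is recovered by distillation from the diol.

Step 5
Reactants: 10 (R)-1,2-epoxy-7-octene; 11 lithium acetylide–ethylenediamine complex, LiC≡CH·H2NCH2CH2NH2 (1.5 equiv)
Product: 12 (4R)-dec-9-en-1-yn-4-ol
Conditions: DMSO, rt; then H2O
Reagents that add atoms: none
Why: SN2 opening of the terminal epoxide by the acetylide at the unsubstituted carbon (epoxide alkynylation) does not touch the C–O stereocentre, so the (R) configuration is carried over unchanged.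

Step 6
Reactants: 12 (4R)-dec-9-en-1-yn-4-ol
Product: 13 (7R)-7-(methoxymethoxy)dec-1-en-9-yne
Conditions: MOMCl (2 equiv), i-Pr2NEt (3 equiv), CH2Cl2, 0 °C → rt
Reagents that add atoms: chloromethyl methyl ether, COCCl
Why: O-Alkylation of the secondary alcohol by the reactive α-chloro ether under amine base (methoxymethyl ether formation) gives an acetal that is inert to organolithiums, to fluoride and to base, without touching the stereocentre.

Step 7
Reactants: 13 (7R)-7-(methoxymethoxy)dec-1-en-9-yne
Product: 15 (5R)-5-(methoxymethoxy)undec-10-en-2-ynoic acid, via lithium acetylide 14 (not isolated)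
Conditions: n-BuLi (1.05 equiv), THF, −78 °C; CO2 (dried gas), −78 → 0 °C; 1 M HCl to pH 3, 0 °C
Reagents that add atoms: carbon dioxide, O=C=O
Why: Deprotonation of the terminal alkyne and carboxylation of the lithium acetylide with CO2 is the standard route to 2-ynoic acids, and the acetal and the terminal alkene are inert to one equivalent of base at low temperature.

Step 8
Reactants: 8 3,5-dimethoxy-2-(trimethylsilyl)phenyl trifluoromethanesulfonate (1.5 equiv); 15 (5R)-5-(methoxymethoxy)undec-10-en-2-ynoic acid
Product: 19 5,7-dimethoxy-2-[(2R)-2-(methoxymethoxy)oct-7-en-1-yl]-4H-chromen-4-one, via 3,5-dimethoxybenzyne 16 (not isolated), via aryl anion ester 17 (not isolated), via ynone phenoxide 18 (not isolated)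
Conditions: CsF (4 equiv), THF, 125 °C, sealed tube
Reagents that add atoms: none
Why: Fluoride attacks silicon of 8 and triflate leaves to give aryne 16, the cesium carboxylate of 15 adds to the aryne carbon remote from the neighbouring methoxy group (future C8a) to give aryl anion 17, and the carbanion at future C4a attacks its own ester carbonyl through a four-membered transition state that collapses to ynone phenoxide 18 with the new C4–C4a bond. The closest known reaction type is the fluoride-induced insertion of arynes into the C–O bond of carboxylic acids, which converts arylpropiolic acids into flavones in the same flask, and 15 differs only in carrying an alkyl chain on the alkyne. Ring C closes by 6-endo-dig oxa-Michael addition of the phenoxide oxygen to the ynone β-carbon (O1–C2), the vinyl anion taking up the proton released from the acid, and the conjugated 4-pyranone is favoured over the 5-exo-dig benzofuranone. No stereocentre is formed, the (R)-carbinol is a spectator, and its acetal is inert to fluoride and to the basic medium. The step needs regioselective addition to the unsymmetrical aryne, secured by the inductive effect of the methoxy group beside the triple bond, which places the developing negative charge ortho to oxygen, and it needs the acyl shift to outrun protonation of 17, secured by the absence of any O–H group other than the acid, by excess CsF that binds HF and by the high temperature.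

Step 9
Reactants: 19 5,7-dimethoxy-2-[(2R)-2-(methoxymethoxy)oct-7-en-1-yl]-4H-chromen-4-one
Product: 20 5-hydroxy-2-[(2R)-2-hydroxyoct-7-en-1-yl]-7-methoxy-4H-chromen-4-one
Conditions: BCl3 (3 equiv, 1 M in CH2Cl2), CH2Cl2, −78 → 0 °C; then H2O, rt
Reagents that add atoms: none
Why: In this chelation-controlled Lewis acid ether cleavage BCl3 binds between the C4 carbonyl and the peri 5-methoxy oxygen so that chloride removes only that methyl group, the same reagent ionises the methoxymethyl acetal, and the unchelated 7-methoxy group and the alkene should survive at or below 0 °C.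

Step 10
Reactants: 20 5-hydroxy-2-[(2R)-2-hydroxyoct-7-en-1-yl]-7-methoxy-4H-chromen-4-one; 21 acrylic acid (5 equiv)
Product: 22 penithochromone T, (2E,8R)-8-hydroxy-9-(5-hydroxy-7-methoxy-4-oxo-4H-chromen-2-yl)non-2-enoic acid
Conditions: second-generation Hoveyda–Grubbs catalyst RuCl2(H2IMes)(=CH–C6H4-2-O-i-Pr) (5 mol%), CH2Cl2, 40 °C
Reagents that add atoms: none
Why: Olefin cross-metathesis of the terminal alkene with excess acrylic acid, an electron-poor partner that hardly homodimerises, should give the conjugated acid with E geometry under thermodynamic control, driven by loss of ethene, and free hydroxyl and carboxyl groups are tolerated by the catalyst.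

Compound list
1 | 3,5-dimethoxyphenol | COc1cc(O)cc(OC)c1 | starting material
2 | 3,5-dimethoxyphenyl N-isopropylcarbamate | COc1cc(OC)cc(OC(=O)NC(C)C)c1 | intermediate
3 | 3,5-dimethoxyphenyl N-(tert-butyldimethylsilyl)-N-isopropylcarbamate | COc1cc(OC)cc(OC(=O)N(C(C)C)[Si](C)(C)C(C)(C)C)c1 | intermediate (not isolated)
4 | 2-lithio derivative of 3, lithium at C2 between the carbamate oxygen and the 3-methoxy group | COc1cc(OC)c([Li])c(OC(=O)N(C(C)C)[Si](C)(C)C(C)(C)C)c1 | intermediate (not isolated)
5 | 3,5-dimethoxy-2-(trimethylsilyl)phenyl N-(tert-butyldimethylsilyl)-N-isopropylcarbamate | COc1cc(OC)c([Si](C)(C)C)c(OC(=O)N(C(C)C)[Si](C)(C)C(C)(C)C)c1 | intermediate (not isolated)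
6 | 3,5-dimethoxy-2-(trimethylsilyl)phenyl N-isopropylcarbamate | COc1cc(OC)c([Si](C)(C)C)c(OC(=O)NC(C)C)c1 | intermediate
7 | 3,5-dimethoxy-2-(trimethylsilyl)phenol, present as its DBU salt | COc1cc(O)c([Si](C)(C)C)c(OC)c1 | intermediate (not isolated)
8 | 3,5-dimethoxy-2-(trimethylsilyl)phenyl trifluoromethanesulfonate | COc1cc(OC)c([Si](C)(C)C)c(OS(=O)(=O)C(F)(F)F)c1 | intermediate
9 | racemic 1,2-epoxy-7-octene, 2-(hex-5-en-1-yl)oxirane | C=CCCCCC1CO1 | starting material
10 | (R)-1,2-epoxy-7-octene, (2R)-2-(hex-5-en-1-yl)oxirane | C=CCCCC[C@@H]1CO1 | intermediate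
11 | lithium acetylide–ethylenediamine complex | [Li]C#C.NCCN | starting material
12 | (4R)-dec-9-en-1-yn-4-ol | C#CC[C@H](O)CCCCC=C | intermediate
13 | (7R)-7-(methoxymethoxy)dec-1-en-9-yne, the MOM ether of 12 | C#CC[C@H](OCOC)CCCCC=C | intermediate
14 | lithium acetylide of 13, [(4R)-4-(methoxymethoxy)dec-9-en-1-yn-1-yl]lithium | [Li]C#CC[C@H](OCOC)CCCCC=C | intermediate (not isolated)
15 | (5R)-5-(methoxymethoxy)undec-10-en-2-ynoic acid | OC(=O)C#CC[C@H](OCOC)CCCCC=C | intermediate
16 | 3,5-dimethoxybenzyne, 1,2-didehydro-3,5-dimethoxybenzene | COC1=CC(OC)=CC#C1 | intermediate (not isolated)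
17 | 3,5-dimethoxyphenyl (5R)-5-(methoxymethoxy)undec-10-en-2-ynoate with the negative charge at ring C2, between the ester oxygen and the 3-methoxy group, cesium counter-ion | COc1cc(OC)[c-]c(OC(=O)C#CC[C@H](OCOC)CCCCC=C)c1.[Cs+] | intermediate (not isolated)
18 | cesium 3,5-dimethoxy-2-[(5R)-5-(methoxymethoxy)undec-10-en-2-ynoyl]phenolate | COc1cc([O-])c(C(=O)C#CC[C@H](OCOC)CCCCC=C)c(OC)c1.[Cs+] | intermediate (not isolated)
19 | 5,7-dimethoxy-2-[(2R)-2-(methoxymethoxy)oct-7-en-1-yl]-4H-chromen-4-one | COc1cc(OC)c2c(=O)cc(C[C@H](OCOC)CCCCC=C)oc2c1 | intermediate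
20 | 5-hydroxy-2-[(2R)-2-hydroxyoct-7-en-1-yl]-7-methoxy-4H-chromen-4-one | COc1cc(O)c2c(=O)cc(C[C@H](O)CCCCC=C)oc2c1 | intermediate
21 | acrylic acid | C=CC(=O)O | starting material
22 | penithochromone T, (2E,8R)-8-hydroxy-9-(5-hydroxy-7-methoxy-4-oxo-4H-chromen-2-yl)non-2-enoic acid | COc1cc(O)c2c(=O)cc(C[C@H](O)CCCC/C=C/C(=O)O)oc2c1 | target

Total step count: 10 steps.
Longest linear sequence: 7 steps (steps 4, 5, 6, 7, 8, 9 and 10, from epoxide 9). The arene branch (steps 1, 2 and 3) joins at step 8.

Steps most likely to fail

Step 8. The aryl anion may be protonated before the acyl shift, so that only O-arylation occurs. The ynoate may also lose CO2 at the reaction temperature, base may trigger propargyl–allenyl isomerisation with expulsion of the acetal oxygen, or the phenoxide may be arylated by a second aryne. The fallback assembles the chromone by palladium-catalysed carbonylative annulation of an ortho-iodophenol with the terminal alkyne, which is known chemistry. It sets out from aryllithium 4 (generated from 2 exactly as in step 2) and from alkyne 13, and comes back to the route at 19. Quenching 4 with I2 in place of TMSCl should give 2-iodo-3,5-dimethoxyphenyl N-(tert-butyldimethylsilyl)-N-isopropylcarbamate F1, which loses the N-silyl group in the aqueous NaHSO4 work-up to give 2-iodo-3,5-dimethoxyphenyl N-isopropylcarbamate F2. DBU and Et2NH in MeCN at 40 °C should then free 2-iodo-3,5-dimethoxyphenol F3. Heating F3 with 13 under CO (balloon) with PdCl2(PPh3)2 (5 mol%) in Et2NH at 60 °C should give, by oxidative addition, CO insertion and alkynylation, (5R)-1-(2-hydroxy-4,6-dimethoxyphenyl)-5-(methoxymethoxy)undec-10-en-2-yn-1-one F4, the neutral form of 18. The amine should close F4 in the same flask by 6-endo addition to 19.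

Step 9. Demethylation at C7 may set in on warming, the cleaved alkoxymethyl cation may be transferred to the electron-rich ring A, or chloride substitution or dehydration may occur at the boron-bound carbinol. The fallback separates the two ether cleavages and uses no boron halide. It sets out from 19 and comes back at 20. Acid methanolysis of the acetal (catalytic conc. HCl, MeOH, 40 °C) should give 2-[(2R)-2-hydroxyoct-7-en-1-yl]-5,7-dimethoxy-4H-chromen-4-one F5. MgI2·OEt2 in THF at 60 °C, which demethylates only a methoxy group held in a magnesium chelate with the neighbouring carbonyl, should then give 20.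

Step 10. The catalyst may be sequestered by the chelating 5-hydroxy-4-oxo unit or by the carboxylic acid, the double bond may migrate with chain shortening, or 20 may homodimerise. The fallback builds the enoic acid by oxidative cleavage and olefination; it sets out from 20 and comes back at 22. Lemieux–Johnson cleavage with OsO4 (2 mol%), NaIO4 and 2,6-lutidine in dioxane–H2O, selective for the monosubstituted alkene over the electron-poor C2=C3 bond, should give (6R)-6-hydroxy-7-(5-hydroxy-7-methoxy-4-oxo-4H-chromen-2-yl)heptanal F6. Wittig reaction with the stabilised ylide Ph3P=CHCO2t-Bu in CH2Cl2 at rt should give tert-butyl (2E,8R)-8-hydroxy-9-(5-hydroxy-7-methoxy-4-oxo-4H-chromen-2-yl)non-2-enoate F7. TFA in CH2Cl2 at 0 °C → rt should then release 22.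

Further compounds
F1 | step 8 | 2-iodo-3,5-dimethoxyphenyl N-(tert-butyldimethylsilyl)-N-isopropylcarbamate | COc1cc(OC)c(I)c(OC(=O)N(C(C)C)[Si](C)(C)C(C)(C)C)c1
F2 | step 8 | 2-iodo-3,5-dimethoxyphenyl N-isopropylcarbamate | COc1cc(OC)c(I)c(OC(=O)NC(C)C)c1
F3 | step 8 | 2-iodo-3,5-dimethoxyphenol | COc1cc(O)c(I)c(OC)c1
F4 | step 8 | (5R)-1-(2-hydroxy-4,6-dimethoxyphenyl)-5-(methoxymethoxy)undec-10-en-2-yn-1-one | COc1cc(O)c(C(=O)C#CC[C@H](OCOC)CCCCC=C)c(OC)c1
F5 | step 9 | 2-[(2R)-2-hydroxyoct-7-en-1-yl]-5,7-dimethoxy-4H-chromen-4-one | COc1cc(OC)c2c(=O)cc(C[C@H](O)CCCCC=C)oc2c1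
F6 | step 10 | (6R)-6-hydroxy-7-(5-hydroxy-7-methoxy-4-oxo-4H-chromen-2-yl)heptanal | COc1cc(O)c2c(=O)cc(C[C@H](O)CCCCC=O)oc2c1
F7 | step 10 | tert-butyl (2E,8R)-8-hydroxy-9-(5-hydroxy-7-methoxy-4-oxo-4H-chromen-2-yl)non-2-enoate | COc1cc(O)c2c(=O)cc(C[C@H](O)CCCC/C=C/C(=O)OC(C)(C)C)oc2c1
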